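**Plan**
- Retrosynthesis: the oxolane C2–C3 bond is cut first (radical ring closure), then the O1–C2 enol-ether bond (oxa-Michael addition of a carbinol to a terminal ynone), then the ynone C2'–C(sp) bond and the C–I bond of the carbinol fragment, back to a β-keto ester.
- Enabling feature: in the ring O1–C2–C3–C4–C5, C2 carries O1 and lies β to the C2' carbonyl. O1–C2=C1'–C2'(=O) is therefore a β-alkoxyvinyl ketone, and its β-carbon C2 can capture a radical at C3 held by the C4–C5–O1 tether.
- Forward: (3R)-1-iodoheptan-3-ol (C3–C5 plus butyl) is made from methyl 3-oxoheptanoate in three steps and heptadec-1-yn-3-one from pentadecanoyl chloride in two. The two are joined through O1–C2, and the only ring is closed in the last step.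
- Stereochemistry: C5 (R) comes from (R)-BINAP–ruthenium hydrogenation of the ketone. C2 (R) is set by 1,3-induction from C5 in the cyclisation, which places the two ring substituents cis.

Key step: step 7

Remark: (R)-BINAP is taken to give the (3R)-hydroxy ester, as it does for other 3-oxoalkanoates with unbranched alkyl groups; atom labels follow the target (O1, C2 bearing the side chain C1'–C2'=O, C3, C4, C5 bearing butyl).

Step 1
Reactants: 1 methyl 3-oxoheptanoate
Product: 2 methyl (3R)-3-hydroxyheptanoate
Conditions: H2 (50 atm), [RuCl(p-cymene)((R)-BINAP)]Cl (0.2 mol%), MeOH, 50 °C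
Reagents that add atoms: none
Why: Noyori asymmetric hydrogenation of a β-keto ester, in which the chelated ketone is reduced on the face selected by (R)-BINAP and the (3R)-carbinol, the future C5, should result.

Step 2
Reactants: 2 methyl (3R)-3-hydroxyheptanoate
Product: 3 (3R)-heptane-1,3-diol
Conditions: LiAlH4, THF, 0 °C to rt
Reagents that add atoms: none
Why: Hydride reduction of the ester to the primary alcohol with LiAlH4, which does not involve the carbinol centre and so leaves its configuration intact.

Step 3
Reactants: 3 (3R)-heptane-1,3-diol
Product: 4 (3R)-1-iodoheptan-3-ol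
Conditions: I2, PPh3, imidazole, CH2Cl2, 0 °C
Reagents that add atoms: iodine, II
Why: Appel-type iodination, in which the bulky alkoxyphosphonium forms and is displaced (SN2) much faster at the primary hydroxyl, so the secondary carbinol and its configuration should remain untouched.

Step 4
Reactants: 5 pentadecanoyl chloride; 6 bis(trimethylsilyl)acetylene
Product: 7 1-(trimethylsilyl)heptadec-1-yn-3-one
Conditions: AlCl3, CH2Cl2, 0 °C
Reagents that add atoms: none
Why: Friedel–Crafts-type acylation of an alkynylsilane, in which the acylium–AlCl3 complex attacks ipso to silicon and loss of Me3SiCl gives the silyl ynone, whose deactivated triple bond keeps the second silyl group.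

Step 5
Reactants: 7 1-(trimethylsilyl)heptadec-1-yn-3-one
Product: 8 heptadec-1-yn-3-one
Conditions: aq. Na2B4O7 (cat.), MeOH–THF, rt
Reagents that add atoms: none
Why: Base-catalysed protodesilylation of the activated C(sp)–Si bond, for which the weakly basic borate buffer is mild enough not to add methanol or water to the ynone.

Step 6
Reactants: 4 (3R)-1-iodoheptan-3-ol; 8 heptadec-1-yn-3-one
Product: 9 (1E)-1-{[(3R)-1-iodoheptan-3-yl]oxy}heptadec-1-en-3-one
Conditions: N-methylmorpholine (0.3 equiv), CH2Cl2, 0 °C to rt
Reagents that add atoms: none
Why: Amine-catalysed oxa-Michael addition of an alcohol to a terminal ynone, in which addition–elimination through the ammonium enone gives the thermodynamically preferred (E)-β-alkoxyvinyl ketone, the carbinol reacts only at oxygen so C5 keeps its configuration, and the weakly nucleophilic amine should not be alkylated by the primary iodide at this temperature.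

Step 7
Reactants: 9 (1E)-1-{[(3R)-1-iodoheptan-3-yl]oxy}heptadec-1-en-3-one
Product: 10 1-[(2R,5R)-5-butyloxolan-2-yl]hexadecan-2-one
Conditions: Bu3SnH, Et3B (cat.), air, toluene (0.02 M), −78 to −40 °C
Reagents that add atoms: none
Why: Ethyl radicals from Et3B and oxygen start a chain in which the stannyl radical abstracts iodine from C3 of 9, the nucleophilic primary radical adds to C2 (the β-carbon of the alkoxyvinyl ketone), and the resulting α-keto radical at C1' takes hydrogen from Bu3SnH to give 10 and carry the chain. The closest known reaction type is the radical cyclisation of β-alkoxyacrylates and β-alkoxyvinyl ketones, an intramolecular Giese addition. The oxolane (C3, C4, C5, O1, C2) closes in the 5-exo-trig mode by forming the C2–C3 bond. The new stereocentre C2 is controlled by C5: in the chair-like transition state the butyl group at C5 and the (E)-enone arm at C2 both lie pseudo-equatorial, which puts H-2 and H-5 on the same face and should give the 2,5-cis, (2R,5R) isomer. The step needs ring closure to outrun hydrogen transfer to the open-chain radical and needs cis selectivity; the polarity-matched acceptor, the short ether tether, the low tin hydride concentration and low-temperature initiation should secure both.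

**Compound list**
1 | methyl 3-oxoheptanoate | CCCCC(=O)CC(=O)OC | starting material
2 | methyl (3R)-3-hydroxyheptanoate | CCCC[C@@H](O)CC(=O)OC | intermediate
3 | (3R)-heptane-1,3-diol | CCCC[C@@H](O)CCO | intermediate
4 | (3R)-1-iodoheptan-3-ol | CCCC[C@@H](O)CCI | intermediate
5 | pentadecanoyl chloride | CCCCCCCCCCCCCCC(Cl)=O | starting material
6 | bis(trimethylsilyl)acetylene | C[Si](C)(C)C#C[Si](C)(C)C | starting material
7 | 1-(trimethylsilyl)heptadec-1-yn-3-one | CCCCCCCCCCCCCCC(=O)C#C[Si](C)(C)C | intermediate
8 | heptadec-1-yn-3-one | CCCCCCCCCCCCCCC(=O)C#C | intermediate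
9 | (1E)-1-{[(3R)-1-iodoheptan-3-yl]oxy}heptadec-1-en-3-one | CCCCCCCCCCCCCCC(=O)/C=C/O[C@H](CCCC)CCI | intermediate
10 | 1-[(2R,5R)-5-butyloxolan-2-yl]hexadecan-2-one | CCCCCCCCCCCCCCC(=O)C[C@H]1CC[C@@H](CCCC)O1 | target

**Step count**
Total: 7 steps. Longest linear sequence: 5 steps (steps 1, 2, 3, 6, 7).

**Steps most likely to fail**

Step 7. The vinyl ketone may be consumed by stannyl-radical attack on the carbonyl or by oligomerisation before iodine abstraction, or the ring may close with too little cis preference. The fallback keeps the C2–C3 radical closure but uses an ester acceptor and attaches the long chain afterwards. It sets out from 4: N-methylmorpholine-mediated addition to methyl propiolate should give methyl (2E)-3-{[(3R)-1-iodoheptan-3-yl]oxy}prop-2-enoate F1. Closure of F1 under Bu3SnH, Et3B and air in toluene at low temperature should give methyl 2-[(2R,5R)-5-butyloxolan-2-yl]acetate F2. Treatment with Me(MeO)NH·HCl and iPrMgCl in THF at −20 °C should convert the ester into 2-[(2R,5R)-5-butyloxolan-2-yl]-N-methoxy-N-methylacetamide F3. Addition of tetradecylmagnesium bromide (C14H29MgBr, THF, 0 °C) then gives the ketone, and the route is rejoined at 10.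

Step 6. The amine may be alkylated by the primary iodide, or the ynone may oligomerise faster than the hindered secondary carbinol adds. The fallback replaces amine catalysis in the presence of the iodide by an acid-catalysed exchange. It sets out from 8: methanol is added under N-methylmorpholine catalysis, with no iodide present, to give (1E)-1-methoxyheptadec-1-en-3-one F4. Vinylogous transetherification of this enone with 4 (camphorsulfonic acid cat., toluene, 60 °C, 5 Å molecular sieves to take up methanol) should then give the (E)-alkoxyvinyl ketone, and the route is rejoined at 9.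

Step 3. The iodination may not distinguish the two hydroxyls well enough, giving bis-iodide or elimination at the secondary position. The fallback separates activation from displacement. It sets out from 3: tin-acetal-directed monosulfonylation (TsCl, Et3N, Bu2SnO cat., CH2Cl2) should give (3R)-3-hydroxyheptyl 4-methylbenzenesulfonate F5. Finkelstein exchange (NaI, acetone, reflux) then gives the iodide, and the route is rejoined at 4.

**Further compounds**
F1 | step 7 | methyl (2E)-3-{[(3R)-1-iodoheptan-3-yl]oxy}prop-2-enoate | COC(=O)/C=C/O[C@H](CCCC)CCI
F2 | step 7 | methyl 2-[(2R,5R)-5-butyloxolan-2-yl]acetate | COC(=O)C[C@H]1CC[C@@H](CCCC)O1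
F3 | step 7 | 2-[(2R,5R)-5-butyloxolan-2-yl]-N-methoxy-N-methylacetamide | CON(C)C(=O)C[C@H]1CC[C@@H](CCCC)O1
F4 | step 6 | (1E)-1-methoxyheptadec-1-en-3-one | CCCCCCCCCCCCCCC(=O)/C=C/OC
F5 | step 3 | (3R)-3-hydroxyheptyl 4-methylbenzenesulfonate | CCCC[C@@H](O)CCOS(=O)(=O)c1ccc(C)cc1
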